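**Plan**

- Retrosynthetic cuts: C7–OH goes back to C7–Br. The C4–C4a bond of the dihydropyran ring is cut and C4 is returned to C8a, which gives a 1-oxaspiro[4.5]deca-7,9-dien-6-one whose five-membered ring is O1–C2–C3–C4–C8a. Its C8a–O1 bond is then cut (phenol plus tertiary alcohol), then the aryl–CH2 bond (2,6-dibromo-4-methylphenol plus (S)-geranyllinalool), and the latter goes back to geranylgeraniol.
- Enabling feature: C8 carries a hydroxyl ortho to the ring oxygen on C8a, and C4a, the neighbour of C8a, carries C4. An 8-hydroxychroman is therefore the dienone–phenol product of an ortho-quinol spiroether in which C8 is the carbonyl carbon, C8a the spiro carbon and C4a the free dienone terminus.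
- Forward order: the all-E chain comes intact from geranylgeraniol and is joined by B-alkyl Suzuki coupling to the arene carbon that will become C8a. Oxidative dearomatisation closes the spiro tetrahydrofuran, a 1,2-shift of C4 expands it to the dihydropyran ring and restores the benzene ring, and bromine is exchanged for hydroxyl last.
- Stereochemistry: C2 (S) is set by Katsuki–Sharpless epoxidation with L-(+)-diethyl tartrate and its C–O bond is never broken afterwards. The spiro centre is transient, and the bromine serves as blocking group and latent C7 hydroxyl.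

Key step: step 5

Remark: the target is read as the (2S) enantiomer with a (3E,7E) side chain; all-E geranylgeraniol and 2,6-dibromo-4-methylphenol are taken as purchased.

**Step 1**
Reactants: 1 (2E,6E,10E)-geranylgeraniol
Product: 2 [(2S,3S)-3-methyl-3-[(3E,7E)-4,8,12-trimethyltrideca-3,7,11-trien-1-yl]oxiran-2-yl]methanol
Conditions: Ti(OiPr)4 (10 mol %), L-(+)-diethyl tartrate (12 mol %), t-BuOOH (2 equiv, decane), 4 Å MS, CH2Cl2, −20 °C
Reagents that add atoms: tert-butyl hydroperoxide, CC(C)(C)OO
Why: Katsuki–Sharpless asymmetric epoxidation is directed by the allylic hydroxyl, so only the 2,3-alkene of the tetraene should react, and the L-(+)-tartrate ligand is expected to give the (2S,3S)-epoxide, whose C3 becomes C2 of the chroman.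

**Step 2**
Reactants: 2 (2S,3S)-epoxy alcohol
Product: 3 (2R,3S)-2-(iodomethyl)-3-methyl-3-[(3E,7E)-4,8,12-trimethyltrideca-3,7,11-trien-1-yl]oxirane
Conditions: PPh3, I2, imidazole, CH2Cl2, 0 °C
Reagents that add atoms: iodine, II
Why: Appel-type iodination of the primary alcohol under imidazole buffering should leave the epoxide, the alkenes and both stereocentres untouched (the descriptor at C2 changes only because of the priority of iodine).

**Step 3**
Reactants: 3 epoxy iodide
Product: 4 (3S,6E,10E)-3,7,11,15-tetramethylhexadeca-1,6,10,14-tetraen-3-ol, (S)-geranyllinalool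
Conditions: activated Zn dust, AcOH (2 equiv), EtOH, 0 °C → rt
Reagents that add atoms: none
Why: Zinc insertion into the C–I bond and β-elimination of the epoxide oxygen (Boord-type reductive ring opening) should give the tertiary allylic alcohol with the (S) configuration carried over, because the carbinol C–O bond is not broken.

**Step 4**
Reactants: 4 (S)-geranyllinalool; 5 2,6-dibromo-4-methylphenol
Product: 7 2-bromo-6-[(3S,6E,10E)-3-hydroxy-3,7,11,15-tetramethylhexadeca-6,10,14-trien-1-yl]-4-methylphenol, via B-alkyl-9-BBN borane 6 (not isolated)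
Conditions: 9-BBN dimer (0.75 equiv), THF, 0 °C → rt; then 5 (3 equiv), PdCl2(dppf) (5 mol %), 3 M aq K3PO4, DMF, 60 °C
Reagents that add atoms: none
Why: 9-BBN should hydroborate the monosubstituted vinyl group much faster than the trisubstituted alkenes (and faster than it reacts with the hindered tertiary hydroxyl) with boron on the terminal carbon, and the B-alkyl Suzuki–Miyaura coupling then joins this carbon to one C–Br of the symmetric dibromophenol, whose excess should hold the coupling at the mono stage.

**Step 5**
Reactants: 7 bromophenol with tertiary alcohol side chain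
Product: 9 (2S)-7-bromo-2,5-dimethyl-2-[(3E,7E)-4,8,12-trimethyltrideca-3,7,11-trien-1-yl]-3,4-dihydro-2H-1-benzopyran-8-ol, via spirodienone 8 (not isolated)
Conditions: PhI(OAc)2 (1.05 equiv), (CF3)2CHOH/CH2Cl2 (1:4), −20 °C; cold aq NaHCO3 wash, solvent switch to CH2Cl2 (solution not stored); BF3·OEt2 (0.3 equiv), −78 → −20 °C
Reagents that add atoms: none
Why: Proposed new method: PhI(OAc)2 binds the phenol oxygen to trivalent iodine and makes the ring a phenoxenium equivalent with positive charge only on the two ortho carbons and the para carbon, so the tethered tertiary hydroxyl should close the tetrahydrofuran by 5-exo attack on the chain-bearing ortho carbon and give the 6,6-disubstituted cyclohexa-2,4-dienone 8; BF3 on the dienone oxygen then gives a hydroxypentadienyl cation, the ring CH2 migrates from the spiro carbon to the neighbouring unsubstituted dienone terminus (1,2-shift, ring expansion of the five-membered oxacycle to the dihydropyran), and loss of the proton at that terminus restores the arene as the 8-hydroxychroman. The closest known reaction types are the acid-mediated dienone–phenol rearrangement of 4-alkoxy-4-alkylcyclohexa-2,5-dienones, including para-spiroether dienones that give chroman-6-ols, and the 1,2-alkyl shift of 6,6-dialkylcyclohexa-2,4-dienones, so the ortho-spiroether case rests on analogy. Carbon rather than oxygen should migrate because the migration origin then becomes an oxocarbenium ion stabilised by the ring oxygen, and migration can only go to the CH terminus because the other neighbour of the spiro carbon is the carbonyl carbon. The spiro carbon is a transient stereocentre that forms as a mixture and is erased on aromatisation, while C2 keeps the (S) configuration of the carbinol because none of its bonds is broken. The step needs ipso attack at the alkylated ortho carbon rather than capture at the methyl-bearing para carbon, and a shift that is faster than ionisation of the tertiary C2–O bond or protonation of the polyene; the intramolecular hydroxyl in a non-nucleophilic fluoro alcohol, the bromine that blocks the second ortho carbon and should slow dimerisation of the dienone, and a carbonyl-bound Lewis acid at low temperature are relied on for this.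

**Step 6**
Reactants: 9 7-bromochroman-8-ol
Product: 12 (2S)-2,5-dimethyl-2-[(3E,7E)-4,8,12-trimethyltrideca-3,7,11-trien-1-yl]-3,4-dihydro-2H-1-benzopyran-7,8-diol, via dilithio aryl phenoxide 10 (not isolated), via dimethyl arylboronate 11 (not isolated)
Conditions: n-BuLi (3 equiv), THF, −78 → 0 °C; B(OMe)3 (4 equiv), −78 °C → rt; 30% aq H2O2, aq NaOH, 0 °C; degassed aq NH4Cl work-up under Ar
Reagents that add atoms: hydrogen peroxide, OO
Why: Bromine–lithium exchange on the lithium phenoxide, trapping with B(OMe)3 and oxidative 1,2-migration of the aryl group from boron to oxygen (ipso-hydroxylation of an arylboronate) should replace bromine by hydroxyl at C7 without touching the alkenes, the chroman ether or C2.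

**Compound list**

1 | (2E,6E,10E)-3,7,11,15-tetramethylhexadeca-2,6,10,14-tetraen-1-ol (geranylgeraniol) | CC(C)=CCC/C(C)=C/CC/C(C)=C/CC/C(C)=C/CO | starting material
2 | [(2S,3S)-3-methyl-3-[(3E,7E)-4,8,12-trimethyltrideca-3,7,11-trien-1-yl]oxiran-2-yl]methanol | CC(C)=CCC/C(C)=C/CC/C(C)=C/CC[C@]1(C)O[C@H]1CO | intermediate
3 | (2R,3S)-2-(iodomethyl)-3-methyl-3-[(3E,7E)-4,8,12-trimethyltrideca-3,7,11-trien-1-yl]oxirane | CC(C)=CCC/C(C)=C/CC/C(C)=C/CC[C@]1(C)O[C@H]1CI | intermediate
4 | (3S,6E,10E)-3,7,11,15-tetramethylhexadeca-1,6,10,14-tetraen-3-ol ((S)-geranyllinalool) | CC(C)=CCC/C(C)=C/CC/C(C)=C/CC[C@](C)(O)C=C | intermediate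
5 | 2,6-dibromo-4-methylphenol | Cc1cc(Br)c(O)c(Br)c1 | starting material
6 | B-alkyl-9-BBN adduct of 4, boron on the terminal carbon, carbinol centre unchanged (not isolated) | CC(C)=CCC/C(C)=C/CC/C(C)=C/CC[C@](C)(O)CCB1C2CCCC1CCC2 | intermediate
7 | 2-bromo-6-[(3S,6E,10E)-3-hydroxy-3,7,11,15-tetramethylhexadeca-6,10,14-trien-1-yl]-4-methylphenol | CC(C)=CCC/C(C)=C/CC/C(C)=C/CC[C@](C)(O)CCc1cc(C)cc(Br)c1O | intermediate
8 | (2S)-7-bromo-2,9-dimethyl-2-[(3E,7E)-4,8,12-trimethyltrideca-3,7,11-trien-1-yl]-1-oxaspiro[4.5]deca-7,9-dien-6-one, both configurations at the spiro carbon (not isolated) | CC(C)=CCC/C(C)=C/CC/C(C)=C/CC[C@@]1(C)CCC2(O1)C=C(C)C=C(Br)C2=O | intermediate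
9 | (2S)-7-bromo-2,5-dimethyl-2-[(3E,7E)-4,8,12-trimethyltrideca-3,7,11-trien-1-yl]-3,4-dihydro-2H-1-benzopyran-8-ol | CC(C)=CCC/C(C)=C/CC/C(C)=C/CC[C@@]1(C)CCc2c(C)cc(Br)c(O)c2O1 | intermediate
10 | lithium (2S)-7-lithio-2,5-dimethyl-2-[(3E,7E)-4,8,12-trimethyltrideca-3,7,11-trien-1-yl]-3,4-dihydro-2H-1-benzopyran-8-olate (not isolated) | CC(C)=CCC/C(C)=C/CC/C(C)=C/CC[C@@]1(C)CCc2c(C)cc([Li])c(O[Li])c2O1 | intermediate
11 | dimethyl arylboronate at C7 of the lithium chroman-8-olate (not isolated) | CC(C)=CCC/C(C)=C/CC/C(C)=C/CC[C@@]1(C)CCc2c(C)cc(B(OC)OC)c(O[Li])c2O1 | intermediate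
12 | (2S)-2,5-dimethyl-2-[(3E,7E)-4,8,12-trimethyltrideca-3,7,11-trien-1-yl]-3,4-dihydro-2H-1-benzopyran-7,8-diol | CC(C)=CCC/C(C)=C/CC/C(C)=C/CC[C@@]1(C)CCc2c(C)cc(O)c(O)c2O1 | target

**Count**

Total steps: 6. Longest linear sequence: 6 steps (1 → 12); compound 5 enters in step 4.

**Steps most likely to fail**

1. Step 5 (oxidative dearomatisation and ring expansion).
 - What may go wrong: the oxidised phenol may be captured at the methyl-bearing para carbon by acetate or solvent, or lose a proton from the para-methyl group, instead of spirocyclising. The dienone may dimerise by [4+2] cycloaddition before it rearranges. The Lewis acid may ionise the tertiary C2–O bond (loss of configuration or elimination), oxygen may migrate instead of carbon, or the polyene may be protonated and cyclise.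
 - Fallback (known chemistry), from 4 back to 12: 4-methylcatechol with MOMCl and i-Pr2NEt should give 1,2-bis(methoxymethoxy)-4-methylbenzene F1. Directed ortho-lithiation (n-BuLi, TMEDA, THF, 0 °C) next to the OMOM group remote from the methyl group and quenching with BrCl2C–CCl2Br should give 1-bromo-2,3-bis(methoxymethoxy)-5-methylbenzene F2. Iodination with NIS at the position para to the 3-OMOM group, between bromine and methyl, should give 3-bromo-2-iodo-4,5-bis(methoxymethoxy)-1-methylbenzene F3. Borane 6, made from 4 as in step 4, would be coupled at the C–I bond (PdCl2(dppf), aq K3PO4, DMF) to give (3S,6E,10E)-1-[2-bromo-3,4-bis(methoxymethoxy)-6-methylphenyl]-3,7,11,15-tetramethylhexadeca-6,10,14-trien-3-ol F4. Intramolecular C–O coupling of the tertiary alcohol with the aryl bromide (Pd(OAc)2, 2-(di-tert-butylphosphino)-1,1'-binaphthyl, Cs2CO3, toluene, 80 °C) forms the O1–C8a bond with the carbinol C–O bond untouched and should give (2S)-7,8-bis(methoxymethoxy)-2,5-dimethyl-2-[(3E,7E)-4,8,12-trimethyltrideca-3,7,11-trien-1-yl]-3,4-dihydro-2H-1-benzopyran F5. HCl in MeOH at rt removes both MOM groups and returns to 12.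

2. Step 6 (bromine to hydroxyl).
 - What may go wrong: bromine–lithium exchange on the electron-rich lithium phenoxide may be incomplete, the aryllithium may be alkylated by the 1-bromobutane formed, or it may be protonated before borylation.
 - Fallback, from 9 back to 12, by C–H formylation and Dakin oxidation instead of halogen–metal exchange: hydrodebromination (Pd(OAc)2, PPh3, HCO2Na, DMF, 80 °C) should give (2S)-2,5-dimethyl-2-[(3E,7E)-4,8,12-trimethyltrideca-3,7,11-trien-1-yl]-3,4-dihydro-2H-1-benzopyran-8-ol F6. Ortho-formylation at C7, the only free ortho position (MgCl2, Et3N, paraformaldehyde, MeCN, reflux), should give (2S)-8-hydroxy-2,5-dimethyl-2-[(3E,7E)-4,8,12-trimethyltrideca-3,7,11-trien-1-yl]-3,4-dihydro-2H-1-benzopyran-7-carbaldehyde F7. Dakin oxidation (H2O2, aq NaOH, THF, 0 °C) with hydrolysis of the aryl formate returns to 12.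

3. Step 4 (hydroboration and B-alkyl Suzuki coupling).
 - What may go wrong: both C–Br bonds may couple, oxidative addition into the bromophenoxide may be slow enough for the alkylborane to decompose (protodeboronation, β-hydride elimination), or 9-BBN may be consumed by the tertiary hydroxyl.
 - Fallback, from 4 back to 7, by a Heck reaction and chemoselective alkene reduction instead of an sp3–sp2 coupling: 2-bromo-4-methylphenol is iodinated (NIS, cat. TsOH, MeCN) to 2-bromo-6-iodo-4-methylphenol F8. Ligand-free Heck coupling of F8 with the vinyl group of 4 at the C–I bond (Pd(OAc)2, n-Bu4NCl, NaHCO3, DMF, 60 °C) should give 2-bromo-6-[(1E,3S,6E,10E)-3-hydroxy-3,7,11,15-tetramethylhexadeca-1,6,10,14-tetraen-1-yl]-4-methylphenol F9. Diimide (2-nitrobenzenesulfonylhydrazide, Et3N, CH2Cl2, rt) should reduce the 1,2-disubstituted styrenyl alkene in preference to the trisubstituted alkenes and return to 7.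

**Further compounds**

F1 | step 5 | 1,2-bis(methoxymethoxy)-4-methylbenzene | COCOc1ccc(C)cc1OCOC
F2 | step 5 | 1-bromo-2,3-bis(methoxymethoxy)-5-methylbenzene | COCOc1cc(C)cc(Br)c1OCOC
F3 | step 5 | 3-bromo-2-iodo-4,5-bis(methoxymethoxy)-1-methylbenzene | COCOc1cc(C)c(I)c(Br)c1OCOC
F4 | step 5 | (3S,6E,10E)-1-[2-bromo-3,4-bis(methoxymethoxy)-6-methylphenyl]-3,7,11,15-tetramethylhexadeca-6,10,14-trien-3-ol | CC(C)=CCC/C(C)=C/CC/C(C)=C/CC[C@](C)(O)CCc1c(C)cc(OCOC)c(OCOC)c1Br
F5 | step 5 | (2S)-7,8-bis(methoxymethoxy)-2,5-dimethyl-2-[(3E,7E)-4,8,12-trimethyltrideca-3,7,11-trien-1-yl]-3,4-dihydro-2H-1-benzopyran | CC(C)=CCC/C(C)=C/CC/C(C)=C/CC[C@@]1(C)CCc2c(C)cc(OCOC)c(OCOC)c2O1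
F6 | step 6 | (2S)-2,5-dimethyl-2-[(3E,7E)-4,8,12-trimethyltrideca-3,7,11-trien-1-yl]-3,4-dihydro-2H-1-benzopyran-8-ol | CC(C)=CCC/C(C)=C/CC/C(C)=C/CC[C@@]1(C)CCc2c(C)ccc(O)c2O1
F7 | step 6 | (2S)-8-hydroxy-2,5-dimethyl-2-[(3E,7E)-4,8,12-trimethyltrideca-3,7,11-trien-1-yl]-3,4-dihydro-2H-1-benzopyran-7-carbaldehyde | CC(C)=CCC/C(C)=C/CC/C(C)=C/CC[C@@]1(C)CCc2c(C)cc(C=O)c(O)c2O1
F8 | step 4 | 2-bromo-6-iodo-4-methylphenol | Cc1cc(Br)c(O)c(I)c1
F9 | step 4 | 2-bromo-6-[(1E,3S,6E,10E)-3-hydroxy-3,7,11,15-tetramethylhexadeca-1,6,10,14-tetraen-1-yl]-4-methylphenol | CC(C)=CCC/C(C)=C/CC/C(C)=C/CC[C@](C)(O)/C=C/c1cc(C)cc(Br)c1O
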